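**Retrosynthetic overview**

- Feature: C2 of the pyran ring (ring B) carries, besides O1 and its methyl group, the ring olefin C3=C4 and the side-chain bond C2–C1'. Cutting both back to vinyl groups makes C2 the prochiral carbon of an aryl bis(vinyl)methylcarbinyl ether.
- C2'–C3' is cut by a B-alkyl Suzuki coupling between the hydroborated 2-vinyl group and an (E)-vinyl iodide; the (Z)-enoate of that iodide comes from a Still–Gennari olefination.
- Ring A is present from the start. Ring B is the only ring formed, by enantioselective ring-closing metathesis of the styrene onto one of the two enantiotopic vinyl groups (forms C3=C4, fixes C2).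
- The triene comes from 2-methylhydroquinone by silylation, ortho-formylation, methylenation, O-alkylation with diethyl 2-bromo-2-methylmalonate, reduction, double oxidation and double methylenation.

Key step: step 8

Remark 1: the C6 phenol is carried as a triisopropylsilyl ether, chosen over the tert-butyldimethylsilyl ether because an aryl tert-butyldimethylsilyl ether is at risk under KOtBu, Cs2CO3 in DMF and aqueous phosphate.

Remark 2: which antipode of the diolate gives the (R)-chromene cannot be derived for this substrate class. The choice is fixed by the first run, the sense being assigned by carrying a sample through to the target and comparing the sign of rotation with authentic (R)-sargachromenol.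

**Route**

Step 1
Reactants: 1 2-methylhydroquinone
Product: 2 2-methyl-4-[(triisopropylsilyl)oxy]phenol
Conditions: iPr3SiCl (1.0 equiv), imidazole, DMF, 0 °C
Reagents that add atoms: triisopropylsilyl chloride, CC(C)[Si](Cl)(C(C)C)C(C)C
Why: Silyl ether formation, in which the bulky silyl chloride should take the hydroxyl group without an ortho substituent in preference to the one next to the methyl group.

Step 2
Reactants: 2 2-methyl-4-[(triisopropylsilyl)oxy]phenol
Product: 3 2-hydroxy-3-methyl-5-[(triisopropylsilyl)oxy]benzaldehyde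
Conditions: MgCl2, Et3N, (CH2O)n, MeCN, reflux
Reagents that add atoms: paraformaldehyde (as formaldehyde), C=O
Why: Magnesium-mediated ortho-formylation (Casnati–Skattebøl reaction), in which the magnesium phenoxide delivers formaldehyde to the only free ortho position and a second formaldehyde oxidises the benzylic alkoxide to the aldehyde.

Step 3
Reactants: 3 2-hydroxy-3-methyl-5-[(triisopropylsilyl)oxy]benzaldehyde
Product: 4 2-methyl-4-[(triisopropylsilyl)oxy]-6-vinylphenol
Conditions: Ph3PCH3Br, KOtBu (2.5 equiv each), THF, 0 °C to rt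
Reagents that add atoms: methyltriphenylphosphonium bromide, C[P+](c1ccccc1)(c1ccccc1)c1ccccc1.[Br-]
Why: Wittig methylenation with excess ylide, the first equivalent being used up by the phenol, is a standard route from salicylaldehydes to 2-vinylphenols.

Step 4
Reactants: 4 2-methyl-4-[(triisopropylsilyl)oxy]-6-vinylphenol; 5 diethyl 2-bromo-2-methylmalonate
Product: 6 diethyl 2-methyl-2-{2-methyl-4-[(triisopropylsilyl)oxy]-6-vinylphenoxy}malonate
Conditions: Cs2CO3, DMF, 50 °C
Reagents that add atoms: none
Why: Williamson-type O-alkylation of the caesium phenoxide with the doubly activated tertiary α-bromo diester, a substitution known for phenols with 2-bromo-2-methylmalonates, gives an ether that has no α-hydrogen and so cannot enolise.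

Step 5
Reactants: 6 diethyl 2-methyl-2-{2-methyl-4-[(triisopropylsilyl)oxy]-6-vinylphenoxy}malonate
Product: 7 2-methyl-2-{2-methyl-4-[(triisopropylsilyl)oxy]-6-vinylphenoxy}propane-1,3-diol
Conditions: LiAlH4, THF, 0 °C
Reagents that add atoms: none
Why: Hydride reduction of both esters with LiAlH4 to the 1,3-diol should leave the aryl silyl ether and the styrene untouched at 0 °C.

Step 6
Reactants: 7 2-methyl-2-{2-methyl-4-[(triisopropylsilyl)oxy]-6-vinylphenoxy}propane-1,3-diol
Product: 8 2-methyl-2-{2-methyl-4-[(triisopropylsilyl)oxy]-6-vinylphenoxy}propanedial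
Conditions: (COCl)2, DMSO, CH2Cl2, −78 °C; Et3N, −78 to 0 °C; used crude
Reagents that add atoms: none
Why: Double Swern oxidation should give the 2,2-disubstituted malondialdehyde, which has no α-hydrogen and therefore cannot enolise or undergo aldol reactions.

Step 7
Reactants: 8 2-methyl-2-{2-methyl-4-[(triisopropylsilyl)oxy]-6-vinylphenoxy}propanedial
Product: 9 triisopropyl{3-methyl-4-[(3-methylpenta-1,4-dien-3-yl)oxy]-5-vinylphenoxy}silane
Conditions: Ph3PCH3Br, KN(SiMe3)2, THF, −78 °C to rt
Reagents that add atoms: methyltriphenylphosphonium bromide, C[P+](c1ccccc1)(c1ccccc1)c1ccccc1.[Br-]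
Why: Double Wittig methylenation with a ylide made from a non-nucleophilic base turns both formyl groups into the two enantiotopic vinyl groups on the prochiral carbinol carbon.

Step 8
Reactants: 9 triisopropyl{3-methyl-4-[(3-methylpenta-1,4-dien-3-yl)oxy]-5-vinylphenoxy}silane
Product: 10 (R)-triisopropyl[(2,8-dimethyl-2-vinyl-2H-chromen-6-yl)oxy]silane
Conditions: Mo(N-2,6-iPr2C6H3)(CHCMe2Ph)[3,3'-di-tert-butyl-5,5',6,6'-tetramethylbiphenyl-2,2'-diolate] (5 mol%, enantiomer giving the (R)-chromene), C6H6, 22 to 50 °C, N2, ethylene vented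
Reagents that add atoms: none
Why: Proposed new method: a desymmetrising enantioselective ring-closing metathesis of an aryl bis(vinyl)carbinyl ether onto an ortho styrene has not been shown for this substrate class; the closest known reaction types are the molybdenum-catalysed enantioselective ring-closing metathesis of achiral trienes to unsaturated cyclic tertiary ethers and the ring-closing metathesis of 2-vinylphenyl allyl ethers to 2H-chromenes, and the same mechanism should apply. The hexavalent molybdenum neophylidene should exchange first onto the styrene, the only olefin not attached to a quaternary sp3 carbon, to give an aryl-substituted alkylidene. This alkylidene adds [2+2] to one of the two enantiotopic vinyl groups on C2 and the molybdacyclobutane cycloreverts, which forms the C3=C4 bond, closes ring B as a six-membered ring by ring-closing metathesis with the new double bond inside the ring, and sets ethylene free. The configuration at C2 is set in this ring-closing addition by the axially chiral biphenyl-2,2'-diolate together with the arylimido ligand, which should leave room for the methyl group and the spectator vinyl group in only one arrangement. The step needs only selectivity between the two enantiotopic vinyl groups, since the substrate allows no other ring size; the product cannot racemise by metathesis through its remaining vinyl group because that would require a three- or four-membered ring, and venting ethylene suppresses ring-opening back to 9.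

Step 9
Reactants: 11 methyl 2-[bis(2,2,2-trifluoroethoxy)phosphoryl]acetate; 12 5-bromo-2-methylpent-2-ene
Product: 13 methyl 2-[bis(2,2,2-trifluoroethoxy)phosphoryl]-6-methylhept-5-enoate (racemic)
Conditions: NaH, DMF, 0 °C; then 12, NaI (cat.), 50 °C
Reagents that add atoms: none
Why: C-alkylation of the sodium salt of the stabilised phosphonoacetate with the primary homoallylic bromide, with iodide catalysis to help a slow SN2 step.

Step 10
Reactants: 14 pent-4-yn-1-ol
Product: 16 (E)-5-iodo-4-methylpent-4-en-1-ol, via alkenylalane 15 (not isolated)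
Conditions: AlMe3, Cp2ZrCl2 (25 mol%), CH2Cl2, 0 °C to rt; I2, THF, −30 °C; aq. K2CO3 work-up
Reagents that add atoms: trimethylaluminium, C[Al](C)C; iodine, II
Why: Negishi zirconium-catalysed carboalumination adds methyl and aluminium syn across the alkyne with aluminium on the terminal carbon, and iodinolysis with retention gives the (E)-vinyl iodide.

Step 11
Reactants: 16 (E)-5-iodo-4-methylpent-4-en-1-ol
Product: 17 (E)-5-iodo-4-methylpent-4-enal
Conditions: Dess–Martin periodinane, CH2Cl2, 0 °C to rt
Reagents that add atoms: none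
Why: Dess–Martin oxidation of the primary alcohol to the aldehyde under near-neutral conditions that leave the vinyl iodide intact.

Step 12
Reactants: 13 methyl 2-[bis(2,2,2-trifluoroethoxy)phosphoryl]-6-methylhept-5-enoate; 17 (E)-5-iodo-4-methylpent-4-enal
Product: 18 methyl (2Z,6E)-7-iodo-6-methyl-2-(4-methylpent-3-en-1-yl)hepta-2,6-dienoate
Conditions: KN(SiMe3)2, 18-crown-6, THF, −78 °C
Reagents that add atoms: none
Why: Still–Gennari olefination, in which the electron-poor bis(trifluoroethyl) phosphonate under dissociating conditions eliminates quickly from the kinetically formed adduct and should give the (Z)-enoate with the ester cis to the new chain.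

Step 13
Reactants: 10 (R)-triisopropyl[(2,8-dimethyl-2-vinyl-2H-chromen-6-yl)oxy]silane; 18 methyl (2Z,6E)-7-iodo-6-methyl-2-(4-methylpent-3-en-1-yl)hepta-2,6-dienoate
Product: 20 methyl (2Z,6E)-9-[(R)-2,8-dimethyl-6-(triisopropylsilyloxy)-2H-chromen-2-yl]-6-methyl-2-(4-methylpent-3-en-1-yl)nona-2,6-dienoate, via alkylborane 19 (not isolated)
Conditions: 9-BBN dimer, THF, 0 °C to rt; then aq. K3PO4, 18, Pd(dppf)Cl2 (5 mol%), AsPh3, DMF, rt
Reagents that add atoms: 9-borabicyclo[3.3.1]nonane, B1C2CCCC1CCC2 (its boron and ring stay in intermediate 19 only)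
Why: 9-BBN should hydroborate the monosubstituted vinyl group anti-Markovnikov in preference to the 1,2-disubstituted C3=C4 olefin, and the B-alkyl Suzuki–Miyaura coupling joins C2' to C3' with retention of the (E)-geometry of the vinyl iodide while C2 is not touched.

Step 14
Reactants: 20 methyl (2Z,6E)-9-[(R)-2,8-dimethyl-6-(triisopropylsilyloxy)-2H-chromen-2-yl]-6-methyl-2-(4-methylpent-3-en-1-yl)nona-2,6-dienoate
Product: 21 methyl (2Z,6E)-9-[(R)-6-hydroxy-2,8-dimethyl-2H-chromen-2-yl]-6-methyl-2-(4-methylpent-3-en-1-yl)nona-2,6-dienoate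
Conditions: Bu4NF, AcOH, THF, 0 °C to rt
Reagents that add atoms: none
Why: Fluoride-induced cleavage of the aryl silyl ether, buffered with acetic acid so that the ester and the chromene are not exposed to strong base.

Step 15
Reactants: 21 methyl (2Z,6E)-9-[(R)-6-hydroxy-2,8-dimethyl-2H-chromen-2-yl]-6-methyl-2-(4-methylpent-3-en-1-yl)nona-2,6-dienoate
Product: 22 (R)-sargachromenol
Conditions: LiOH, THF/MeOH/H2O, rt to 40 °C, argon; then 1 M HCl to pH 3, 0 °C
Reagents that add atoms: lithium hydroxide, [Li+].[OH-]
Why: Saponification of the methyl ester under exclusion of oxygen followed by mild acidification should leave the (Z)-olefin and C2 unchanged.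

**Compound list**

1 | 2-methylhydroquinone | Cc1cc(O)ccc1O | starting material
2 | 2-methyl-4-[(triisopropylsilyl)oxy]phenol | Cc1cc(O[Si](C(C)C)(C(C)C)C(C)C)ccc1O | intermediate
3 | 2-hydroxy-3-methyl-5-[(triisopropylsilyl)oxy]benzaldehyde | Cc1cc(O[Si](C(C)C)(C(C)C)C(C)C)cc(C=O)c1O | intermediate
4 | 2-methyl-4-[(triisopropylsilyl)oxy]-6-vinylphenol | C=Cc1cc(O[Si](C(C)C)(C(C)C)C(C)C)cc(C)c1O | intermediate
5 | diethyl 2-bromo-2-methylmalonate | CCOC(=O)C(C)(Br)C(=O)OCC | starting material
6 | diethyl 2-methyl-2-{2-methyl-4-[(triisopropylsilyl)oxy]-6-vinylphenoxy}malonate | CCOC(=O)C(C)(Oc1c(C)cc(O[Si](C(C)C)(C(C)C)C(C)C)cc1C=C)C(=O)OCC | intermediate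
7 | 2-methyl-2-{2-methyl-4-[(triisopropylsilyl)oxy]-6-vinylphenoxy}propane-1,3-diol | CC(CO)(CO)Oc1c(C)cc(O[Si](C(C)C)(C(C)C)C(C)C)cc1C=C | intermediate
8 | 2-methyl-2-{2-methyl-4-[(triisopropylsilyl)oxy]-6-vinylphenoxy}propanedial | CC(C=O)(C=O)Oc1c(C)cc(O[Si](C(C)C)(C(C)C)C(C)C)cc1C=C | intermediate
9 | triisopropyl{3-methyl-4-[(3-methylpenta-1,4-dien-3-yl)oxy]-5-vinylphenoxy}silane | C=CC(C)(C=C)Oc1c(C)cc(O[Si](C(C)C)(C(C)C)C(C)C)cc1C=C | intermediate
10 | (R)-triisopropyl[(2,8-dimethyl-2-vinyl-2H-chromen-6-yl)oxy]silane | C=C[C@]1(C)C=Cc2cc(O[Si](C(C)C)(C(C)C)C(C)C)cc(C)c2O1 | intermediate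
11 | methyl 2-[bis(2,2,2-trifluoroethoxy)phosphoryl]acetate | COC(=O)CP(=O)(OCC(F)(F)F)OCC(F)(F)F | starting material
12 | 5-bromo-2-methylpent-2-ene | CC(C)=CCCBr | starting material
13 | methyl 2-[bis(2,2,2-trifluoroethoxy)phosphoryl]-6-methylhept-5-enoate (racemic) | COC(=O)C(CCC=C(C)C)P(=O)(OCC(F)(F)F)OCC(F)(F)F | intermediate
14 | pent-4-yn-1-ol | C#CCCCO | starting material
15 | (E)-{5-[(dimethylalumanyl)oxy]-2-methylpent-1-en-1-yl}dimethylalane (formed in the flask) | C[Al](C)OCCC/C(C)=C/[Al](C)C | intermediate
16 | (E)-5-iodo-4-methylpent-4-en-1-ol | OCCC/C(C)=C/I | intermediate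
17 | (E)-5-iodo-4-methylpent-4-enal | O=CCC/C(C)=C/I | intermediate
18 | methyl (2Z,6E)-7-iodo-6-methyl-2-(4-methylpent-3-en-1-yl)hepta-2,6-dienoate | CC(C)=CCC/C(=C/CC/C(C)=C/I)C(=O)OC | intermediate
19 | 9-{2-[(R)-2,8-dimethyl-6-(triisopropylsilyloxy)-2H-chromen-2-yl]ethyl}-9-borabicyclo[3.3.1]nonane (formed in the flask) | C1CCC2CCCC1B2CC[C@]1(C)C=Cc2cc(O[Si](C(C)C)(C(C)C)C(C)C)cc(C)c2O1 | intermediate
20 | methyl (2Z,6E)-9-[(R)-2,8-dimethyl-6-(triisopropylsilyloxy)-2H-chromen-2-yl]-6-methyl-2-(4-methylpent-3-en-1-yl)nona-2,6-dienoate | CC(C)=CCC/C(=C/CC/C(C)=C/CC[C@]1(C)C=Cc2cc(O[Si](C(C)C)(C(C)C)C(C)C)cc(C)c2O1)C(=O)OC | intermediate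
21 | methyl (2Z,6E)-9-[(R)-6-hydroxy-2,8-dimethyl-2H-chromen-2-yl]-6-methyl-2-(4-methylpent-3-en-1-yl)nona-2,6-dienoate | CC(C)=CCC/C(=C/CC/C(C)=C/CC[C@]1(C)C=Cc2cc(O)cc(C)c2O1)C(=O)OC | intermediate
22 | (R)-sargachromenol, (2Z,6E)-9-[(2R)-6-hydroxy-2,8-dimethyl-2H-chromen-2-yl]-6-methyl-2-(4-methylpent-3-en-1-yl)nona-2,6-dienoic acid | CC(C)=CCC/C(=C/CC/C(C)=C/CC[C@]1(C)C=Cc2cc(O)cc(C)c2O1)C(=O)O | target

**Step count**

Total step count: 15.
Longest linear sequence: 11 steps (steps 1 to 8, then 13, 14 and 15, from 2-methylhydroquinone).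

**Steps most likely to fail**

1. Step 8 (the one step proposed beyond known substrate scope). The chiral pocket may discriminate poorly between the methyl group and the spectator vinyl group during the ring-closing addition, giving low selectivity between the enantiotopic vinyl groups. Ring-opening of the product by the molybdenum methylidene under ethylene may erode the selectivity further, and the hindered aryl-substituted alkylidene may turn over slowly. Fallback, setting out from 9 and coming back at 10: ring closure of 9 with the second-generation Grubbs catalyst RuCl2(H2IMes)(PCy3)(=CHPh) in CH2Cl2 at 40 °C, a known route from 2-vinylphenyl allyl ethers to 2H-chromenes, should give racemic triisopropyl[(2,8-dimethyl-2-vinyl-2H-chromen-6-yl)oxy]silane F1. Preparative HPLC on a chiral stationary phase (cellulose tris(3,5-dimethylphenylcarbamate)) would then separate 10 from (S)-triisopropyl[(2,8-dimethyl-2-vinyl-2H-chromen-6-yl)oxy]silane F2, which is set aside.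

2. Step 4. Substitution at the tertiary carbon of 5 by the doubly ortho-substituted phenoxide may be outrun by bromine transfer to the electron-rich ring or by dehydrobromination of 5. Fallback, setting out from 4 and coming back at 6: alkylation of 4 with ethyl 2-bromopropanoate (K2CO3, DMF), an unhindered SN2 reaction at a secondary α-bromo ester, should give racemic ethyl 2-{2-methyl-4-[(triisopropylsilyl)oxy]-6-vinylphenoxy}propanoate F3. Deprotonation with LiN(iPr)2 in THF at −78 °C and C-acylation of the ester enolate with ethyl chloroformate would then give 6.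

3. Step 7. The basic ylide may deformylate the 2,2-disubstituted malondialdehyde 8 by retro-Claisen-type C–C cleavage, or 8 may hydrate and oligomerise before both olefinations are complete. Fallback, setting out from 7 and coming back at 9, with the two arms converted one after the other so that no dialdehyde is formed:
   - Monoacylation of 7 with pivaloyl chloride and pyridine should give racemic 3-hydroxy-2-methyl-2-{2-methyl-4-[(triisopropylsilyl)oxy]-6-vinylphenoxy}propyl pivalate F4.
   - Dess–Martin oxidation gives 2-methyl-3-oxo-2-{2-methyl-4-[(triisopropylsilyl)oxy]-6-vinylphenoxy}propyl pivalate F5.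
   - Wittig methylenation gives 2-methyl-2-{2-methyl-4-[(triisopropylsilyl)oxy]-6-vinylphenoxy}but-3-en-1-yl pivalate F6.
   - Reductive removal of the pivalate with iBu2AlH at −78 °C gives 2-methyl-2-{2-methyl-4-[(triisopropylsilyl)oxy]-6-vinylphenoxy}but-3-en-1-ol F7.
   - A second Dess–Martin oxidation gives 2-methyl-2-{2-methyl-4-[(triisopropylsilyl)oxy]-6-vinylphenoxy}but-3-enal F8, and a second Wittig methylenation gives 9.

Further compounds
F1 | step 8 | racemic triisopropyl[(2,8-dimethyl-2-vinyl-2H-chromen-6-yl)oxy]silane | C=CC1(C)C=Cc2cc(O[Si](C(C)C)(C(C)C)C(C)C)cc(C)c2O1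
F2 | step 8 | (S)-triisopropyl[(2,8-dimethyl-2-vinyl-2H-chromen-6-yl)oxy]silane | C=C[C@@]1(C)C=Cc2cc(O[Si](C(C)C)(C(C)C)C(C)C)cc(C)c2O1
F3 | step 4 | ethyl 2-{2-methyl-4-[(triisopropylsilyl)oxy]-6-vinylphenoxy}propanoate (racemic) | CCOC(=O)C(C)Oc1c(C)cc(O[Si](C(C)C)(C(C)C)C(C)C)cc1C=C
F4 | step 7 | 3-hydroxy-2-methyl-2-{2-methyl-4-[(triisopropylsilyl)oxy]-6-vinylphenoxy}propyl pivalate (racemic) | CC(C)(C)C(=O)OCC(C)(CO)Oc1c(C)cc(O[Si](C(C)C)(C(C)C)C(C)C)cc1C=C
F5 | step 7 | 2-methyl-3-oxo-2-{2-methyl-4-[(triisopropylsilyl)oxy]-6-vinylphenoxy}propyl pivalate (racemic) | CC(C)(C)C(=O)OCC(C)(C=O)Oc1c(C)cc(O[Si](C(C)C)(C(C)C)C(C)C)cc1C=C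
F6 | step 7 | 2-methyl-2-{2-methyl-4-[(triisopropylsilyl)oxy]-6-vinylphenoxy}but-3-en-1-yl pivalate (racemic) | CC(C)(C)C(=O)OCC(C)(C=C)Oc1c(C)cc(O[Si](C(C)C)(C(C)C)C(C)C)cc1C=C
F7 | step 7 | 2-methyl-2-{2-methyl-4-[(triisopropylsilyl)oxy]-6-vinylphenoxy}but-3-en-1-ol (racemic) | OCC(C)(C=C)Oc1c(C)cc(O[Si](C(C)C)(C(C)C)C(C)C)cc1C=C
F8 | step 7 | 2-methyl-2-{2-methyl-4-[(triisopropylsilyl)oxy]-6-vinylphenoxy}but-3-enal (racemic) | O=CC(C)(C=C)Oc1c(C)cc(O[Si](C(C)C)(C(C)C)C(C)C)cc1C=C
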